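**Strategy.** Ring B (C1 ketone, C2 carrying the methylene bridge, C3 OMe, C4 acyl, C5 NH2, C6 carbinol) hides a lactic acid unit, C6(OH)(CH3)–C1(=O), next to an enamine carbon C5 at the oxidation level of a nitrile. The key step joins the lithium enolate of the pivalaldehyde acetal of (S)-lactic acid (a temporary dioxolanone ring) to an (E)-3-methoxyalk-2-enenitrile chain on the finished ring A: the enolate adds to the nitrile (C5–C6) trans to the tert-butyl group, and the resulting azadienyl anion closes on the dioxolanone carbonyl (C1–C2), expelling pivalaldehyde. One operation builds ring B, sets C6 and unveils NH2, OH and ketone. Ring A comes from the same acetal.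

Key step: step 10

Assumption: (R)-2-methylbutanoic acid is bought as the single enantiomer.

Step 1
Reactants: 1 (S)-lactic acid; 2 pivalaldehyde
Product: 3 (2S,5S)-2-tert-butyl-5-methyl-1,3-dioxolan-4-one (cis acetal)
Conditions: cat. p-TsOH, cat. H2SO4, pentane, reflux (Dean–Stark); crystallisation from pentane/Et2O at −78 °C
Reagents that add atoms: pivalaldehyde, CC(C)(C)C=O
Why: Acid-catalysed acetalisation with azeotropic removal of water leaves the lactate centre untouched, and the acetal carbon should equilibrate mainly to the cis (2S,5S) isomer, which is isolated by low-temperature crystallisation.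

Step 2
Reactants: 4 dimethyl 2-methylpentanedioate (racemic); 5 acetonitrile
Product: 7 methyl 6-cyano-2-methyl-5-oxohexanoate (racemic), via lithiated acetonitrile 6 (not isolated)
Conditions: MeCN, n-BuLi, THF, −78 °C; then 4, −78 → −40 °C; AcOH
Reagents that add atoms: acetonitrile, CC#N
Why: Crossed Claisen-type acylation of lithiated acetonitrile should take place at the unbranched, less hindered ester, and the β-keto nitrile is at once deprotonated, which stops further attack.

Step 3
Reactants: 7 methyl 6-cyano-2-methyl-5-oxohexanoate; 8 tert-butyl acetate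
Product: 10 tert-butyl 8-cyano-4-methyl-3,7-dioxooctanoate (racemic), via lithium ester enolate 9 (not isolated)
Conditions: tert-butyl acetate, LiN(iPr)2 (excess), THF, −78 °C; then 7, −78 → −30 °C; AcOH
Reagents that add atoms: tert-butyl acetate, CC(=O)OC(C)(C)C
Why: Crossed Claisen condensation of the excess lithium enolate of tert-butyl acetate with the remaining methyl ester, the keto nitrile being masked as its enolate and the β-keto ester leaving the equilibrium as its own enolate.

Step 4
Reactants: 10 tert-butyl 8-cyano-4-methyl-3,7-dioxooctanoate; 11 trimethyl orthoformate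
Product: 12 tert-butyl (2E,7E)-8-cyano-3,7-dimethoxy-4-methylocta-2,7-dienoate (racemic)
Conditions: HC(OMe)3, MeOH, cat. H2SO4, 25 → 45 °C
Reagents that add atoms: trimethyl orthoformate, COC(OC)OC; methanol, CO
Why: Acid-catalysed ketal formation with the orthoformate and loss of methanol should turn both enolisable 1,3-dicarbonyl units into their conjugated methyl enol ethers (thermodynamic E geometry expected; any Z isomer converges later through delocalised anions), which fixes the positions of both methoxy groups of the target.

Step 5
Reactants: 12 tert-butyl (2E,7E)-8-cyano-3,7-dimethoxy-4-methylocta-2,7-dienoate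
Product: 13 (2E,7E)-8-cyano-3,7-dimethoxy-4-methylocta-2,7-dienoic acid (racemic)
Conditions: CF3CO2H, CH2Cl2, 0 → 25 °C
Reagents that add atoms: none
Why: Anhydrous acidolysis of the tert-butyl ester (loss of the tert-butyl cation as isobutene) frees the acid without water, so both enol ethers and the nitrile should remain.

Step 6
Reactants: 13 (2E,7E)-8-cyano-3,7-dimethoxy-4-methylocta-2,7-dienoic acid; 3 (2S,5S)-2-tert-butyl-5-methyl-1,3-dioxolan-4-one
Product: 16 (2S,5R)-2-tert-butyl-5-[(2E,7E)-8-cyano-3,7-dimethoxy-4-methylocta-2,7-dienoyl]-5-methyl-1,3-dioxolan-4-one (both epimers at the chain methine carbon), via acid chloride 14 (not isolated), via sodium enolate 15 (not isolated)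
Conditions: 13, (COCl)2, cat. DMF, CH2Cl2, 0 °C, evaporation; 3, NaN(SiMe3)2, THF, −78 °C; enolate added to 14 in THF at −78 °C
Reagents that add atoms: dioxolanone 3, C[C@@H]1O[C@H](C(C)(C)C)OC1=O
Why: Claisen-type C-acylation of the lactate-derived sodium enolate (self-regeneration of the stereocentre): the planar enolate is attacked trans to the tert-butyl group, so the methyl group stays cis to it and the new quaternary carbon, later the carbinol carbon of ring A, is formed as R, while the silazane set free on enolate formation, unlike a dialkylamine, should not compete for the acid chloride.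

Step 7
Reactants: 16 (2S,5R)-2-tert-butyl-5-[(2E,7E)-8-cyano-3,7-dimethoxy-4-methylocta-2,7-dienoyl]-5-methyl-1,3-dioxolan-4-one
Product: 17 (2E)-5-[(1R,5R)-5-hydroxy-2-methoxy-1,5-dimethyl-4,6-dioxocyclohex-2-en-1-yl]-3-methoxypent-2-enenitrile (ring A alcohol)
Conditions: LiN(SiMe3)2, THF, −78 → −20 °C; AcOH, −78 °C
Reagents that add atoms: none
Why: Vinylogous Dieckmann condensation: reversible γ-deprotonation gives the dienolate, whose tertiary carbon attacks the acylal carbonyl on the face that carries the acyl chain (6-(enolendo)-exo-trig), and loss of pivalaldehyde from the tetrahedral intermediate makes the closure irreversible; the new quaternary centre should be R because, in the cis-fused bicyclic transition state, the acetal oxygen rather than the C-methyl group takes the axial site at the carbinol carbon, and the smaller methyl group of the carbanion (inside position of the dienolate, A(1,3) strain) takes the axial site syn to that oxygen, which leaves the side chain equatorial and trans to the oxygen.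

Step 8
Reactants: 18 (R)-2-methylbutanoic acid
Product: 19 (R)-2-methylbutanoyl chloride
Conditions: (COCl)2, cat. DMF, CH2Cl2, 0 → 25 °C; distillation
Reagents that add atoms: oxalyl chloride, O=C(Cl)C(Cl)=O
Why: Vilsmeier-type activation (chloroiminium salt from DMF and oxalyl chloride) converts the acid into its chloride without any base, so the α-stereocentre cannot be lost through a ketene, and the volatile chloride is purified by distillation and kept for steps 9 and 11.

Step 9
Reactants: 17 ring A alcohol; 19 (R)-2-methylbutanoyl chloride
Product: 20 (1R,3R)-3-[(3E)-4-cyano-3-methoxybut-3-en-1-yl]-4-methoxy-1,3-dimethyl-2,6-dioxocyclohex-4-en-1-yl (2R)-2-methylbutanoate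
Conditions: 19, pyridine, cat. DMAP, CH2Cl2, 0 → 25 °C
Reagents that add atoms: (R)-2-methylbutanoyl chloride 19, CC[C@@H](C)C(=O)Cl
Why: DMAP-catalysed acylation (Steglich-type acyl transfer) of the tertiary α-ketol, with pyridine instead of a trialkylamine so that no ketene forms and the R centre of the acyl group is kept.

Step 10
Reactants: 20 (1R,3R)-3-[(3E)-4-cyano-3-methoxybut-3-en-1-yl]-4-methoxy-1,3-dimethyl-2,6-dioxocyclohex-4-en-1-yl (2R)-2-methylbutanoate; 3 (2S,5S)-2-tert-butyl-5-methyl-1,3-dioxolan-4-one
Product: 23 (1R,3R)-3-{[(5R)-4-amino-5-hydroxy-2-methoxy-5-methyl-6-oxocyclohexa-1,3-dien-1-yl]methyl}-4-methoxy-1,3-dimethyl-2,6-dioxocyclohex-4-en-1-yl (2R)-2-methylbutanoate (ring B amine), via lithium enolate 21 (not isolated), via N-lithio ketimine 22 (not isolated)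
Conditions: 3 (2.2 equiv), LiN(iPr)2 (2.0 equiv), THF, −78 °C; then 20, −78 → −30 °C; AcOH
Reagents that add atoms: dioxolanone 3, C[C@@H]1O[C@H](C(C)(C)C)OC1=O
Why: Proposed new method: the lithium enolate 21 adds through its fully substituted carbon to the sterically open nitrile carbon of 20, which the lithium cation activates by coordination to nitrogen (Thorpe-type addition; the closest known reactions are the condensation of lithium ester enolates with nitriles to β-enamino esters, the Blaise reaction and the alkylation of this same enolate with self-regeneration of the stereocentre), and gives the N-lithio ketimine 22 (bond C5–C6). A proton shift from the γ-methylene group to nitrogen, intramolecular for the E enol ether and relayed by the diisopropylamine set free on enolate formation for any Z isomer so that both converge, gives a 1-azapentadienyl anion whose terminal carbon attacks the acylal carbonyl in a 6-(enolendo)-exo-trig Dieckmann-type closure (bond C1–C2), and collapse of the tetrahedral intermediate with loss of pivalaldehyde makes the reversible first addition productive. The only new stereocentre, carbinol carbon C6, is fixed in the addition by the tert-butyl group of the acetal: the nitrile enters trans to it, so (S)-lactic acid gives the R centre with overall retention. The step needs chemoselectivity for the nitrile over the two ketones and the ester of ring A, and closure through carbon rather than nitrogen; ring A has no acidic hydrogen and only neopentyl-type carbonyl groups, the nitrile is the least hindered electrophile, the enolate is kept in excess over the amide base, and only attack through the γ-carbon gives a six-membered ring. Work-up leaves the free tertiary alcohol, the C1 ketone and, by tautomerisation of the imine, the primary enamine.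

Step 11
Reactants: 23 ring B amine; 19 (R)-2-methylbutanoyl chloride
Product: 24 gilluone B, (1R,3R)-3-{[(5R)-4-amino-5-hydroxy-2-methoxy-5-methyl-3-[(2R)-2-methylbutanoyl]-6-oxocyclohexa-1,3-dien-1-yl]methyl}-4-methoxy-1,3-dimethyl-2,6-dioxocyclohex-4-en-1-yl (2R)-2-methylbutanoate
Conditions: 19, pyridine, CH2Cl2, 0 → 25 °C
Reagents that add atoms: (R)-2-methylbutanoyl chloride 19, CC[C@@H](C)C(=O)Cl
Why: C-Acylation of a primary β-enaminone at its nucleophilic β-carbon C4 of ring B (enamine acylation, as in the reaction of β-aminocrotonates with acid chlorides in pyridine) should give the hydrogen-bonded β-amino enone as the thermodynamic product, while the hindered tertiary alcohol is not acylated without DMAP.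

**Compound list**

1 | (S)-lactic acid | C[C@H](O)C(=O)O | starting material
2 | pivalaldehyde | CC(C)(C)C=O | starting material
3 | (2S,5S)-2-tert-butyl-5-methyl-1,3-dioxolan-4-one | C[C@@H]1O[C@H](C(C)(C)C)OC1=O | intermediate
4 | dimethyl 2-methylpentanedioate (racemic) | COC(=O)CCC(C)C(=O)OC | starting material
5 | acetonitrile | CC#N | starting material
6 | (cyanomethyl)lithium | [Li]CC#N | intermediate
7 | methyl 6-cyano-2-methyl-5-oxohexanoate (racemic) | COC(=O)C(C)CCC(=O)CC#N | intermediate
8 | tert-butyl acetate | CC(=O)OC(C)(C)C | starting material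
9 | lithium enolate of tert-butyl acetate | C=C(O[Li])OC(C)(C)C | intermediate
10 | tert-butyl 8-cyano-4-methyl-3,7-dioxooctanoate (racemic) | CC(C)(C)OC(=O)CC(=O)C(C)CCC(=O)CC#N | intermediate
11 | trimethyl orthoformate | COC(OC)OC | starting material
12 | tert-butyl (2E,7E)-8-cyano-3,7-dimethoxy-4-methylocta-2,7-dienoate (racemic) | CC(C)(C)OC(=O)/C=C(/OC)C(C)CC/C(OC)=C\C#N | intermediate
13 | (2E,7E)-8-cyano-3,7-dimethoxy-4-methylocta-2,7-dienoic acid (racemic) | OC(=O)/C=C(/OC)C(C)CC/C(OC)=C\C#N | intermediate
14 | (2E,7E)-8-cyano-3,7-dimethoxy-4-methylocta-2,7-dienoyl chloride | ClC(=O)/C=C(/OC)C(C)CC/C(OC)=C\C#N | intermediate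
15 | sodium (2S)-2-tert-butyl-5-methyl-1,3-dioxol-4-olate (sodium enolate of 3) | CC1=C(O[Na])O[C@@H](C(C)(C)C)O1 | intermediate
16 | (2S,5R)-2-tert-butyl-5-[(2E,7E)-8-cyano-3,7-dimethoxy-4-methylocta-2,7-dienoyl]-5-methyl-1,3-dioxolan-4-one (both epimers at the chain methine carbon) | C[C@]1(C(=O)/C=C(/OC)C(C)CC/C(OC)=C\C#N)O[C@H](C(C)(C)C)OC1=O | intermediate
17 | (2E)-5-[(1R,5R)-5-hydroxy-2-methoxy-1,5-dimethyl-4,6-dioxocyclohex-2-en-1-yl]-3-methoxypent-2-enenitrile | O[C@]1(C)C(=O)C=C(OC)[C@@](C)(CC/C(OC)=C\C#N)C1=O | intermediate
18 | (R)-2-methylbutanoic acid | CC[C@@H](C)C(=O)O | starting material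
19 | (R)-2-methylbutanoyl chloride | CC[C@@H](C)C(=O)Cl | intermediate
20 | (1R,3R)-3-[(3E)-4-cyano-3-methoxybut-3-en-1-yl]-4-methoxy-1,3-dimethyl-2,6-dioxocyclohex-4-en-1-yl (2R)-2-methylbutanoate | CC[C@@H](C)C(=O)O[C@]1(C)C(=O)C=C(OC)[C@@](C)(CC/C(OC)=C\C#N)C1=O | intermediate
21 | lithium (2S)-2-tert-butyl-5-methyl-1,3-dioxol-4-olate (lithium enolate of 3) | CC1=C(O[Li])O[C@@H](C(C)(C)C)O1 | intermediate
22 | N-lithio ketimine from 21 and the nitrile of 20 (new quaternary carbon R, acetal carbon S) | CC[C@@H](C)C(=O)O[C@]1(C)C(=O)C=C(OC)[C@@](C)(CC/C(OC)=C\C(=N[Li])[C@@]2(C)O[C@H](C(C)(C)C)OC2=O)C1=O | intermediate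
23 | (1R,3R)-3-{[(5R)-4-amino-5-hydroxy-2-methoxy-5-methyl-6-oxocyclohexa-1,3-dien-1-yl]methyl}-4-methoxy-1,3-dimethyl-2,6-dioxocyclohex-4-en-1-yl (2R)-2-methylbutanoate | CC[C@@H](C)C(=O)O[C@]1(C)C(=O)C=C(OC)[C@@](C)(CC2=C(OC)C=C(N)[C@@](C)(O)C2=O)C1=O | intermediate
24 | gilluone B | CC[C@@H](C)C(=O)O[C@]1(C)C(=O)C=C(OC)[C@@](C)(CC2=C(OC)C(C(=O)[C@H](C)CC)=C(N)[C@@](C)(O)C2=O)C1=O | target

Total step count: 11. Longest linear sequence: 9 steps (steps 2 to 7 and 9 to 11, from 4 to 24). Step 1 is a one-step branch that supplies 3 for steps 6 and 10, and step 8 is a one-step branch that supplies 19 for steps 9 and 11.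

**Steps most likely to fail**

Step 10 (Proposed new method). The lithium enolate may be lost before it adds to the weakly electrophilic nitrile carbon, through proton transfer from the γ-methylene group, attack on the carbonyl groups or the ester of ring A, or fragmentation of the enolate on warming. The adduct may also close through nitrogen. The fallback uses known reactions, sets out from 3 and 20 and comes back at 23. Radical bromination of 3 (N-bromosuccinimide, cat. AIBN, CCl4, reflux) gives (2R)-5-bromo-2-tert-butyl-5-methyl-1,3-dioxolan-4-one F1. Its Reformatsky reagent (zinc dust, THF, 40 °C) is a weakly basic zinc enolate with the same facial bias; it is added to the nitrile of 20 in a Blaise reaction, and work-up with aqueous K2CO3 gives the N–H ketimine adduct F2. A separate vinylogous Dieckmann closure (LiN(SiMe3)2, THF, −78 → 0 °C) then gives 23.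

Step 7. The two groups on the attacking carbon, methyl and a primary alkyl chain, differ little in size, so the facial selectivity of the ring closure may be low or may run the other way. Thorpe-type attack of the carbanion on the side-chain nitrile is a second risk. The fallback covers a closure that prefers the other face; it does not repair a merely unselective closure. It sets out from 14 (made from 13 as in step 6) and comes back at 17. The enantiomeric acetal (2R,5R)-2-tert-butyl-5-methyl-1,3-dioxolan-4-one F3 is made from (R)-lactic acid and 2 as in step 1. Deprotonation of F3 with NaN(SiMe3)2 and acylation with 14, as in step 6, gives the (2R,5S)-acyl dioxolanone F4, and ring closure as in step 7 gives the (1R,5S)-hydroxy dione F5, which has the correct quaternary methyl centre and the wrong carbinol centre. The hydroxyl group is removed with SmI2 (THF/MeOH, −78 °C, reductive cleavage of the α-ketol) to give the 2-methyl-1,3-dione F6. Oxygen is put back at the enolisable carbon under reagent control with an enantiopure (camphorsulfonyl)oxaziridine (KN(SiMe3)2, THF, −78 °C), which gives 17. The carbinol centre then no longer depends on the sense of the ring closure.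

Step 11. Acylation may take place at nitrogen instead of at C4 of ring B, and the acyl group may lose its configuration through the ketene under the basic conditions. The fallback sets out from 23 and comes back at 24. Nitrogen is acylated on purpose (19, pyridine, DMAP, CH2Cl2, 40 °C) to give the N-acyl enamide F7. The acyl group is then relayed to carbon by a 1,3-acyl shift to the more stable hydrogen-bonded C-acyl enaminone (DMAP, toluene, 80 °C, Steglich-type acyl transfer; or a photo-Fries-type shift), which gives 24.

Further compounds
F1 | step 10 | (2R)-5-bromo-2-tert-butyl-5-methyl-1,3-dioxolan-4-one (acetal carbon spatially as in 3, mixture at C5) | CC1(Br)O[C@H](C(C)(C)C)OC1=O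
F2 | step 10 | N–H ketimine adduct of the dioxolanone and the nitrile of 20 (protonated form of 22) | CC[C@@H](C)C(=O)O[C@]1(C)C(=O)C=C(OC)[C@@](C)(CC/C(OC)=C\C(=N)[C@@]2(C)O[C@H](C(C)(C)C)OC2=O)C1=O
F3 | step 7 | (2R,5R)-2-tert-butyl-5-methyl-1,3-dioxolan-4-one | C[C@H]1O[C@@H](C(C)(C)C)OC1=O
F4 | step 7 | (2R,5S)-2-tert-butyl-5-[(2E,7E)-8-cyano-3,7-dimethoxy-4-methylocta-2,7-dienoyl]-5-methyl-1,3-dioxolan-4-one | C[C@@]1(C(=O)/C=C(/OC)C(C)CC/C(OC)=C\C#N)O[C@@H](C(C)(C)C)OC1=O
F5 | step 7 | (2E)-5-[(1R,5S)-5-hydroxy-2-methoxy-1,5-dimethyl-4,6-dioxocyclohex-2-en-1-yl]-3-methoxypent-2-enenitrile | O[C@@]1(C)C(=O)C=C(OC)[C@@](C)(CC/C(OC)=C\C#N)C1=O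
F6 | step 7 | (2E)-3-methoxy-5-[(1R)-2-methoxy-1,5-dimethyl-4,6-dioxocyclohex-2-en-1-yl]pent-2-enenitrile (mixture at C5, enolisable) | CC1C(=O)C=C(OC)[C@@](C)(CC/C(OC)=C\C#N)C1=O
F7 | step 11 | N-[(2R)-2-methylbutanoyl] enamide of 23 | CC[C@@H](C)C(=O)O[C@]1(C)C(=O)C=C(OC)[C@@](C)(CC2=C(OC)C=C(NC(=O)[C@H](C)CC)[C@@](C)(O)C2=O)C1=O
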